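## Retrosynthetic overview

1. Disydonol C ← LiAlH4 reduction of a ring B methyl ester and one global hydrogenation (two side-chain alkenes, two O-benzyl groups) ← diarylmethane by Suzuki–Miyaura coupling of a ring A benzylic chloride with a ring B arylboronate.
2. Each half ← an (S)-tertiary homoallylic alcohol. The side chain is finished by cross-metathesis with 3-methylbut-1-ene. The carbinol C–C bond and its configuration come from an intermolecular catalytic asymmetric allylboration of an aryl methyl ketone with an allylboronate (key step, run once per half).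
3. Both ketones ← methyl 4-acetyl-3-hydroxybenzoate (ring B after bromination para to OH) ← methyl 4-bromo-3-hydroxybenzoate by Stille acetylation.
4. No ring is formed: both benzene rings are bought in the one benzoate. Order of events: ketone, allylation, chain extension, aryl–CH2–aryl coupling, deprotection.

Assumption 1: (S)-3,3'-dibromo-1,1'-bi-2-naphthol is taken as the catalyst antipode that delivers allyl to the Si face of the aryl methyl ketones (S product). This is from memory of the acetophenone case, so the sense is checked on the first batch of allylation product and the (R)-catalyst is used if it proves opposite.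
Assumption 2: cross-metathesis products are E/Z mixtures (E major), drawn and named as E; the geometry is erased in step 14.
Convention: atom sources that carry a compound number stand on the Reactants line; "Reagents that add atoms" names the remaining, unnumbered ones.

## Route

Step 1
Reactants: 1 methyl 4-bromo-3-hydroxybenzoate
Product: 3 methyl 4-acetyl-3-hydroxybenzoate, via enol ether 2 (not isolated)
Conditions: tributyl(1-ethoxyvinyl)stannane (1.2 equiv), PdCl2(PPh3)2 (3 mol%), 1,4-dioxane, 100 °C; then 2 M HCl (aq), rt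
Reagents that add atoms: tributyl(1-ethoxyvinyl)stannane CCCC[Sn](CCCC)(CCCC)C(=C)OCC; water O
Why: Stille coupling of the ester-activated aryl bromide needs no base, so the free phenol is tolerated, and dilute acid then hydrolyses the enol ether to the methyl ketone without touching the methyl ester.

Step 2
Reactants: 3 methyl 4-acetyl-3-hydroxybenzoate
Product: 4 methyl 4-acetyl-3-(benzyloxy)benzoate
Conditions: BnBr (1.2 equiv), K2CO3 (2 equiv), DMF, 60 °C
Reagents that add atoms: benzyl bromide BrCc1ccccc1
Why: Williamson ether synthesis; carbonate deprotonates the hydrogen-bonded phenol and the phenoxide displaces bromide (SN2), while ketone and ester are inert.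

Step 3
Reactants: 5 allylmagnesium bromide (1.0 M in Et2O); 6 triisopropyl borate
Product: 8 allyldiisopropoxyborane, via borate ate complex 7 (not isolated)
Conditions: Et2O, −78 °C to rt; then HCl (1.0 equiv, 2 M in Et2O), 0 °C; filter under Ar, distil
Reagents that add atoms: none
Why: Grignard addition to the borate gives the ate complex and one equivalent of HCl removes one isopropoxide as isopropanol, the standard preparation of a distillable allylboronic ester.

Step 4
Reactants: 4 methyl 4-acetyl-3-(benzyloxy)benzoate; 8 allyldiisopropoxyborane (1.5 equiv)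
Product: 10 methyl 3-(benzyloxy)-4-[(2S)-2-hydroxypent-4-en-2-yl]benzoate, via borate ester 9 (not isolated)
Conditions: (S)-3,3'-dibromo-1,1'-bi-2-naphthol (15 mol%), PhCF3/PhMe 3:1, −35 °C, 24 h; then H2O (pH 7 buffer)
Reagents that add atoms: none
Why: Chiral-diol-catalysed asymmetric allylboration of a ketone (Schaus allylboration): exchange of one isopropoxide for the binaphthol gives a more Lewis acidic chiral boronate that transfers allyl through a closed six-membered chair transition state with aryl pseudo-equatorial, Si-face addition setting the S tertiary carbinol, while the ester does not react with the allylboronate.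

Step 5
Reactants: 10 methyl 3-(benzyloxy)-4-[(2S)-2-hydroxypent-4-en-2-yl]benzoate
Product: 11 methyl 3-(benzyloxy)-4-[(2S,4E)-2-hydroxy-6-methylhept-4-en-2-yl]benzoate
Conditions: 3-methylbut-1-ene (10 equiv), second-generation Grubbs catalyst (5 mol%), CH2Cl2, 40 °C, pressure tube
Reagents that add atoms: 3-methylbut-1-ene C=CC(C)C
Why: Olefin cross-metathesis; the unhindered terminal alkene exchanges with the excess volatile partner with loss of ethene, the free tertiary alcohol, ester and benzyl ether are inert to the ruthenium carbene, and the stereocentre is untouched.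

Step 6
Reactants: 11 methyl 3-(benzyloxy)-4-[(2S,4E)-2-hydroxy-6-methylhept-4-en-2-yl]benzoate
Product: 12 (2S,4E)-2-[2-(benzyloxy)-4-(hydroxymethyl)phenyl]-6-methylhept-4-en-2-ol
Conditions: LiAlH4 (2 equiv), THF, 0 °C; aq potassium sodium tartrate work-up
Reagents that add atoms: none
Why: Hydride reduction of the ester to the primary benzylic alcohol; the tertiary alkoxide, isolated alkene and benzyl ether are unaffected.

Step 7
Reactants: 12 (2S,4E)-2-[2-(benzyloxy)-4-(hydroxymethyl)phenyl]-6-methylhept-4-en-2-ol
Product: 14 (2S,4E)-2-[2-(benzyloxy)-4-(chloromethyl)phenyl]-6-methylhept-4-en-2-ol, via mesylate 13 (not isolated)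
Conditions: MsCl (1.2 equiv), LiCl (3 equiv), 2,4,6-collidine (1.5 equiv), DMF, 0 °C to rt
Reagents that add atoms: methanesulfonyl chloride CS(=O)(=O)Cl (stays in 13 only); lithium chloride [Li+].[Cl-] (Cl of 14)
Why: Collington–Meyers chlorination; the primary benzylic alcohol is sulfonylated far faster than the hindered tertiary one and chloride displaces the benzylic mesylate by SN2 under non-acidic conditions that spare the tertiary benzylic alcohol.

Step 8
Reactants: 3 methyl 4-acetyl-3-hydroxybenzoate
Product: 15 methyl 4-acetyl-2-bromo-5-hydroxybenzoate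
Conditions: NBS (1.05 equiv), MeCN, 0 °C to rt, dark
Reagents that add atoms: N-bromosuccinimide O=C1CCC(=O)N1Br
Why: Electrophilic aromatic bromination; OH directs para, one ortho site carries the acetyl group and the other is squeezed between OH and CO2Me, so bromine enters para to OH, and ring bromination of a phenol outruns α-bromination of the ketone under neutral conditions.

Step 9
Reactants: 15 methyl 4-acetyl-2-bromo-5-hydroxybenzoate
Product: 16 methyl 4-acetyl-5-(benzyloxy)-2-bromobenzoate
Conditions: BnBr (1.2 equiv), K2CO3 (2 equiv), DMF, 60 °C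
Reagents that add atoms: benzyl bromide BrCc1ccccc1
Why: Williamson ether synthesis as in step 2; the aryl bromide is inert to carbonate and benzyl bromide.

Step 10
Reactants: 16 methyl 4-acetyl-5-(benzyloxy)-2-bromobenzoate; 8 allyldiisopropoxyborane (1.5 equiv)
Product: 18 methyl 5-(benzyloxy)-2-bromo-4-[(2S)-2-hydroxypent-4-en-2-yl]benzoate, via borate ester 17 (not isolated)
Conditions: (S)-3,3'-dibromo-1,1'-bi-2-naphthol (15 mol%), PhCF3/PhMe 3:1, −35 °C, 24 h; then H2O (pH 7 buffer)
Reagents that add atoms: none
Why: The same Schaus asymmetric allylboration as in step 4, with the same chair transition state and Si-face addition giving the S carbinol; the bromine sits meta to the ketone and does not interfere, and neither aryl bromide nor ester reacts with the boronate.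

Step 11
Reactants: 18 methyl 5-(benzyloxy)-2-bromo-4-[(2S)-2-hydroxypent-4-en-2-yl]benzoate
Product: 19 methyl 5-(benzyloxy)-2-bromo-4-[(2S,4E)-2-hydroxy-6-methylhept-4-en-2-yl]benzoate
Conditions: 3-methylbut-1-ene (10 equiv), second-generation Grubbs catalyst (5 mol%), CH2Cl2, 40 °C, pressure tube
Reagents that add atoms: 3-methylbut-1-ene C=CC(C)C
Why: Olefin cross-metathesis as in step 5; the aryl bromide is inert to the ruthenium carbene.

Step 12
Reactants: 19 methyl 5-(benzyloxy)-2-bromo-4-[(2S,4E)-2-hydroxy-6-methylhept-4-en-2-yl]benzoate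
Product: 20 methyl 5-(benzyloxy)-4-[(2S,4E)-2-hydroxy-6-methylhept-4-en-2-yl]-2-(4,4,5,5-tetramethyl-1,3,2-dioxaborolan-2-yl)benzoate
Conditions: B2pin2 (1.3 equiv), PdCl2(dppf) (5 mol%), KOAc (3 equiv), 1,4-dioxane, 85 °C
Reagents that add atoms: bis(pinacolato)diboron CC1(C)OB(OC1(C)C)B1OC(C)(C)C(C)(C)O1
Why: Miyaura borylation; zerovalent palladium inserts into the ester-activated C–Br bond, acetate-assisted transmetalation with the diboron and reductive elimination give the arylboronate, KOAc is too weak a base for Suzuki homocoupling, and alcohol, internal alkene and ester survive.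

Step 13
Reactants: 14 (2S,4E)-2-[2-(benzyloxy)-4-(chloromethyl)phenyl]-6-methylhept-4-en-2-ol; 20 methyl 5-(benzyloxy)-4-[(2S,4E)-2-hydroxy-6-methylhept-4-en-2-yl]-2-(4,4,5,5-tetramethyl-1,3,2-dioxaborolan-2-yl)benzoate (1.1 equiv)
Product: 21 methyl 5-(benzyloxy)-2-{3-(benzyloxy)-4-[(2S,4E)-2-hydroxy-6-methylhept-4-en-2-yl]benzyl}-4-[(2S,4E)-2-hydroxy-6-methylhept-4-en-2-yl]benzoate
Conditions: Pd(OAc)2 (5 mol%), SPhos (10 mol%), K3PO4 (3 equiv), PhMe/H2O 10:1, 80 °C
Reagents that add atoms: none
Why: Suzuki–Miyaura coupling of a benzylic chloride with an arylboronate; oxidative addition into the benzylic C–Cl bond, phosphate-promoted transmetalation and reductive elimination form the diarylmethane, the benzylpalladium intermediate has no β-hydrogen, and the bulky electron-rich phosphine copes with the ortho-substituted boronate.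

Step 14
Reactants: 21 methyl 5-(benzyloxy)-2-{3-(benzyloxy)-4-[(2S,4E)-2-hydroxy-6-methylhept-4-en-2-yl]benzyl}-4-[(2S,4E)-2-hydroxy-6-methylhept-4-en-2-yl]benzoate
Product: 22 methyl 5-hydroxy-2-{3-hydroxy-4-[(2S)-2-hydroxy-6-methylheptan-2-yl]benzyl}-4-[(2S)-2-hydroxy-6-methylheptan-2-yl]benzoate
Conditions: H2 (1 atm), 10% Pd/C, NaHCO3 (solid), EtOAc, rt; stop at full conversion
Reagents that add atoms: none
Why: Heterogeneous catalytic hydrogenation saturates both alkenes and hydrogenolyses both aryl benzyl ethers in one operation; under neutral buffered conditions the tertiary benzylic alcohols and the diarylmethane are not cleaved, and no primary benzylic C–O bond is present yet.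

Step 15
Reactants: 22 methyl 5-hydroxy-2-{3-hydroxy-4-[(2S)-2-hydroxy-6-methylheptan-2-yl]benzyl}-4-[(2S)-2-hydroxy-6-methylheptan-2-yl]benzoate
Product: 23 disydonol C
Conditions: LiAlH4 (6 equiv), THF, 0 °C to 40 °C; aq potassium sodium tartrate/NH4Cl work-up at pH 7
Reagents that add atoms: none
Why: Hydride reduction of the only remaining carbonyl group to the benzylic alcohol; the four acidic OH groups merely consume hydride, and the neutral work-up avoids acid that could ionise the tertiary benzylic alcohols.

## Compound list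

1 | methyl 4-bromo-3-hydroxybenzoate | COC(=O)c1ccc(Br)c(O)c1 | starting material
2 | methyl 4-(1-ethoxyethenyl)-3-hydroxybenzoate | CCOC(=C)c1ccc(C(=O)OC)cc1O | intermediate
3 | methyl 4-acetyl-3-hydroxybenzoate | CC(=O)c1ccc(C(=O)OC)cc1O | intermediate
4 | methyl 4-acetyl-3-(benzyloxy)benzoate | CC(=O)c1ccc(C(=O)OC)cc1OCc1ccccc1 | intermediate
5 | allylmagnesium bromide | C=CC[Mg]Br | starting material
6 | triisopropyl borate | CC(C)OB(OC(C)C)OC(C)C | starting material
7 | bromomagnesium allyltriisopropoxyborate | C=CC[B-](OC(C)C)(OC(C)C)OC(C)C.[Mg+2].[Br-] | intermediate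
8 | allyldiisopropoxyborane (diisopropyl allylboronate) | C=CCB(OC(C)C)OC(C)C | intermediate
9 | (2S)-2-[2-(benzyloxy)-4-(methoxycarbonyl)phenyl]pent-4-en-2-yl diisopropyl borate | C=CC[C@](C)(OB(OC(C)C)OC(C)C)c1ccc(C(=O)OC)cc1OCc1ccccc1 | intermediate
10 | methyl 3-(benzyloxy)-4-[(2S)-2-hydroxypent-4-en-2-yl]benzoate | C=CC[C@](C)(O)c1ccc(C(=O)OC)cc1OCc1ccccc1 | intermediate
11 | methyl 3-(benzyloxy)-4-[(2S,4E)-2-hydroxy-6-methylhept-4-en-2-yl]benzoate | CC(C)/C=C/C[C@](C)(O)c1ccc(C(=O)OC)cc1OCc1ccccc1 | intermediate
12 | (2S,4E)-2-[2-(benzyloxy)-4-(hydroxymethyl)phenyl]-6-methylhept-4-en-2-ol | CC(C)/C=C/C[C@](C)(O)c1ccc(CO)cc1OCc1ccccc1 | intermediate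
13 | 3-(benzyloxy)-4-[(2S,4E)-2-hydroxy-6-methylhept-4-en-2-yl]benzyl methanesulfonate | CC(C)/C=C/C[C@](C)(O)c1ccc(COS(C)(=O)=O)cc1OCc1ccccc1 | intermediate
14 | (2S,4E)-2-[2-(benzyloxy)-4-(chloromethyl)phenyl]-6-methylhept-4-en-2-ol | CC(C)/C=C/C[C@](C)(O)c1ccc(CCl)cc1OCc1ccccc1 | intermediate
15 | methyl 4-acetyl-2-bromo-5-hydroxybenzoate | CC(=O)c1cc(Br)c(C(=O)OC)cc1O | intermediate
16 | methyl 4-acetyl-5-(benzyloxy)-2-bromobenzoate | CC(=O)c1cc(Br)c(C(=O)OC)cc1OCc1ccccc1 | intermediate
17 | (2S)-2-[2-(benzyloxy)-5-bromo-4-(methoxycarbonyl)phenyl]pent-4-en-2-yl diisopropyl borate | C=CC[C@](C)(OB(OC(C)C)OC(C)C)c1cc(Br)c(C(=O)OC)cc1OCc1ccccc1 | intermediate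
18 | methyl 5-(benzyloxy)-2-bromo-4-[(2S)-2-hydroxypent-4-en-2-yl]benzoate | C=CC[C@](C)(O)c1cc(Br)c(C(=O)OC)cc1OCc1ccccc1 | intermediate
19 | methyl 5-(benzyloxy)-2-bromo-4-[(2S,4E)-2-hydroxy-6-methylhept-4-en-2-yl]benzoate | CC(C)/C=C/C[C@](C)(O)c1cc(Br)c(C(=O)OC)cc1OCc1ccccc1 | intermediate
20 | methyl 5-(benzyloxy)-4-[(2S,4E)-2-hydroxy-6-methylhept-4-en-2-yl]-2-(4,4,5,5-tetramethyl-1,3,2-dioxaborolan-2-yl)benzoate | CC(C)/C=C/C[C@](C)(O)c1cc(B2OC(C)(C)C(C)(C)O2)c(C(=O)OC)cc1OCc1ccccc1 | intermediate
21 | methyl 5-(benzyloxy)-2-{3-(benzyloxy)-4-[(2S,4E)-2-hydroxy-6-methylhept-4-en-2-yl]benzyl}-4-[(2S,4E)-2-hydroxy-6-methylhept-4-en-2-yl]benzoate | CC(C)/C=C/C[C@](C)(O)c1ccc(Cc2cc([C@@](C)(O)C/C=C/C(C)C)c(OCc3ccccc3)cc2C(=O)OC)cc1OCc1ccccc1 | intermediate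
22 | methyl 5-hydroxy-2-{3-hydroxy-4-[(2S)-2-hydroxy-6-methylheptan-2-yl]benzyl}-4-[(2S)-2-hydroxy-6-methylheptan-2-yl]benzoate | CC(C)CCC[C@](C)(O)c1ccc(Cc2cc([C@@](C)(O)CCCC(C)C)c(O)cc2C(=O)OC)cc1O | intermediate
23 | disydonol C, (2S)-2-[2-hydroxy-4-({4-hydroxy-2-(hydroxymethyl)-5-[(2S)-2-hydroxy-6-methylheptan-2-yl]phenyl}methyl)phenyl]-6-methylheptan-2-ol | CC(C)CCC[C@](C)(O)c1ccc(Cc2cc([C@@](C)(O)CCCC(C)C)c(O)cc2CO)cc1O | target

## Step count and risks

Total steps: 15 (including the one-step preparation of allylboronate 8).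
Longest linear sequence: 9 steps from 1 (steps 1, 8, 9, 10, 11, 12, 13, 14, 15; the ring A line 1, 2, 4, 5, 6, 7, 13, 14, 15 is equally long).

Three steps most likely to fail:

Step 4 (its repeat, step 10, shares the risk). The ortho-benzyloxy group twists the ketone out of conjugation and the para ester speeds the uncatalysed background allylation, so rate or enantioselectivity may fall short of the values known for simple acetophenones. The catalyst sense also rests on Assumption 1. Fallback, setting out from 4 and coming back at 10: a zinc-mediated Barbier allylation (allyl bromide, Zn dust, THF/saturated aq NH4Cl, rt) is chemoselective for the ketone over the ester and gives racemic methyl 3-(benzyloxy)-4-(2-hydroxypent-4-en-2-yl)benzoate F1. Preparative chiral SFC (amylose-type phase, CO2/MeOH) then supplies the S enantiomer, which is 10. If only the brominated ketone misbehaves, the fallback given for step 8 removes step 10 from the route.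

Step 8. The phenol is deactivated by two carbonyl groups, so ring bromination may be slow enough for α-bromination of the acetyl group or over-bromination to compete. Fallback, setting out from 11 and coming back at 20: 11 already holds the stereocentre and the side chain, and an ester-directed ortho C–H borylation (B2pin2, [Ir(OMe)(cod)]2, P[3,5-(CF3)2C6H3]3, octane, 80 °C) places boron next to the CO2Me group. Of the two ortho sites, the one flanked by the benzyloxy group is blocked, so boron enters para to the benzyloxy group and gives 20 directly. No new compound is made (F0), and steps 8 to 12 drop out.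

Step 13. The boronate is flanked by an ortho ester, so transmetalation may be slow and protodeboronation, hydrolysis or homocoupling of the benzylic chloride can take over. Fallback, setting out from 14 and 19 and coming back at 21, with the polarity of the coupling reversed: 14 is borylated at the benzylic carbon (B2pin2, Pd(dba)2, P(4-MeOC6H4)3, KOAc, toluene, 50 °C) to (2S,4E)-2-{2-(benzyloxy)-4-[(4,4,5,5-tetramethyl-1,3,2-dioxaborolan-2-yl)methyl]phenyl}-6-methylhept-4-en-2-ol F2. This unhindered primary benzylboronate is then coupled with the ester-activated aryl bromide 19 (PdCl2(dppf), K3PO4, 1,4-dioxane/H2O, 90 °C) to give 21, which also makes step 12 unnecessary.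

## Further compounds

F1 | step 4 | racemic methyl 3-(benzyloxy)-4-(2-hydroxypent-4-en-2-yl)benzoate | C=CCC(C)(O)c1ccc(C(=O)OC)cc1OCc1ccccc1
F0 | step 8 | none | none
F2 | step 13 | (2S,4E)-2-{2-(benzyloxy)-4-[(4,4,5,5-tetramethyl-1,3,2-dioxaborolan-2-yl)methyl]phenyl}-6-methylhept-4-en-2-ol | CC(C)/C=C/C[C@](C)(O)c1ccc(CB2OC(C)(C)C(C)(C)O2)cc1OCc1ccccc1
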